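**Retrosynthetic overview**
- The target is unmasked last from its 5,8-bis(MOM) ether. Ring A is bought as hydroquinone, and ring B is the only ring that has to be made.
- Key disconnection, C3–C4 of ring B: the protected chromanone is an isomer of an achiral 2-(alk-1-en-2-yloxy)benzaldehyde. One enantioselective intramolecular alkene hydroacylation closes ring B, creates the C4 ketone and sets C2, the only stereocentre.
- Enabling feature: C4 sits on C4a of ring A directly beside C8a–O1, C3 is a bare CH2, and C2 carries O1 and one H. Removing that H makes C2=C3 a 1,1-disubstituted aryl enol ether whose =CH2 end lies 1,6 to a formyl C–H on ring A.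
- The enol ether comes from an aryl ester by methylenation (this brings C3). The formyl group comes from lithiation of the ring CH between O1 and the C5 oxygen (this brings C4). The ester comes from 2,5-bis(methoxymethoxy)phenol and (Z)-octadec-13-enoic acid.
- The acid comes from hex-1-yne and 12-bromododecanoic acid, with Z-selective semihydrogenation done before any rhodium chemistry.

Key step: step 8

Assumption: the absolute sense of induction in step 8 cannot be derived with certainty from the carbon-tethered precedents, so the first experiment settles which enantiomer of DTBM-SEGPHOS is to be used.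

Step 1
Reactants: 1 hex-1-yne; 2 12-bromododecanoic acid
Product: 4 octadec-13-ynoic acid, via lithium hex-1-yn-1-ide 3 (not isolated)
Conditions: 1 (2.5 equiv), n-BuLi (2.4 equiv), THF, −78 to 0 °C; DMPU, then 2, 0 °C to rt; aq. HCl work-up
Reagents that add atoms: n-butyllithium, [Li]CCCC (the lithium of 3)
Why: SN2 alkylation of a lithium acetylide with a primary bromide in a dipolar aprotic cosolvent is the standard entry to acetylenic fatty acids; one equivalent of 3 is spent on the acid proton and the carboxylate is inert to the second.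

Step 2
Reactants: 4 octadec-13-ynoic acid
Product: 5 (13Z)-octadec-13-enoic acid
Conditions: H2 (1 atm), Pd/CaCO3 poisoned with Pb(OAc)2, quinoline, EtOAc, rt
Reagents that add atoms: none
Why: Lindlar semihydrogenation adds H2 syn on the poisoned palladium surface to give the Z-alkene, and quinoline holds the reduction at the alkene stage.

Step 3
Reactants: 6 hydroquinone
Product: 7 1,4-bis(methoxymethoxy)benzene
Conditions: NaH (2.4 equiv), MOMCl (2.4 equiv), DMF, 0 °C to rt
Reagents that add atoms: chloromethyl methyl ether (MOMCl), COCCl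
Why: Williamson-type double O-alkylation of the bis-phenoxide installs MOM groups that later direct both lithiations and leave under mild acid that spares the Z-alkene and C2.

Step 4
Reactants: 7 1,4-bis(methoxymethoxy)benzene
Product: 10 2,5-bis(methoxymethoxy)phenol, via 2,5-bis(methoxymethoxy)phenyllithium 8 (not isolated), via dimethyl arylboronate 9 (not isolated)
Conditions: n-BuLi, THF, 0 °C to rt; B(OMe)3, −78 °C to rt; AcOH, 30% aq. H2O2, 0 °C to rt
Reagents that add atoms: n-butyllithium, [Li]CCCC (the lithium of 8); trimethyl borate, COB(OC)OC (boron and methoxy groups of 9); hydrogen peroxide, OO (the phenol oxygen of 10)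
Why: Directed ortho-metalation (all four ring CH are equivalent and each lies next to an OMOM group) is followed by borylation and peroxide oxidation of the arylboronate with 1,2-aryl shift from boron to oxygen.

Step 5
Reactants: 5 (13Z)-octadec-13-enoic acid; 10 2,5-bis(methoxymethoxy)phenol
Product: 11 2,5-bis(methoxymethoxy)phenyl (13Z)-octadec-13-enoate
Conditions: DCC, DMAP (cat.), CH2Cl2, 0 °C to rt
Reagents that add atoms: none
Why: Steglich esterification is reliable for phenols with unbranched acids and neutral enough for the MOM ethers and the Z-alkene.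

Step 6
Reactants: 11 2,5-bis(methoxymethoxy)phenyl (13Z)-octadec-13-enoate
Product: 12 1,4-bis(methoxymethoxy)-2-{[(14Z)-nonadeca-1,14-dien-2-yl]oxy}benzene
Conditions: Cp2TiMe2 (2.5 equiv), toluene, 70 °C, dark; Et3N-deactivated silica
Reagents that add atoms: dimethyltitanocene Cp2TiMe2, [CH3-].[CH3-].[Ti+4].[cH-]1cccc1.[cH-]1cccc1
Why: In the Petasis methylenation thermally formed Cp2Ti=CH2 adds to the ester carbonyl and the oxatitanacyclobutane collapses to the enol ether, a reaction established for aryl esters, non-basic and indifferent to internal alkenes and acetals; this CH2 becomes C3.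

Step 7
Reactants: 12 1,4-bis(methoxymethoxy)-2-{[(14Z)-nonadeca-1,14-dien-2-yl]oxy}benzene
Product: 14 3,6-bis(methoxymethoxy)-2-{[(14Z)-nonadeca-1,14-dien-2-yl]oxy}benzaldehyde, via ring-lithiated enol ether 13 (not isolated)
Conditions: n-BuLi, TMEDA, THF, −78 to 0 °C; DMF, −78 °C to rt; pH 7 buffer
Reagents that add atoms: n-butyllithium, [Li]CCCC (the lithium of 13); N,N-dimethylformamide, CN(C)C=O (formyl carbon and oxygen of 14)
Why: Directed ortho-metalation and formylation act at the ring CH flanked by the enol-ether oxygen and an OMOM group, the cooperative in-between site that is also lithiated in 1,2,4-trialkoxybenzenes, and the enol ether has no alpha-vinylic hydrogen to compete; this carbon becomes C4.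

Step 8
Reactants: 14 3,6-bis(methoxymethoxy)-2-{[(14Z)-nonadeca-1,14-dien-2-yl]oxy}benzaldehyde
Product: 15 (2R)-2-[(12Z)-heptadec-12-en-1-yl]-5,8-bis(methoxymethoxy)-2,3-dihydro-4H-chromen-4-one
Conditions: [Rh(cod)Cl]2 (2.5 mol %), DTBM-SEGPHOS (5 mol %, enantiomer chosen for the required 2R configuration of 15), NaB[3,5-(CF3)2C6H3]4 (5 mol %), degassed THF, 60 °C, argon
Reagents that add atoms: none
Why: Proposed new method: the cationic bisphosphine complex of monovalent rhodium binds the enol-ether alkene of 14 and inserts into the neighbouring formyl C–H bond, the hydride of the resulting acyl hydride of trivalent rhodium migrates to C2 so that rhodium ends on the terminal CH2 (C3) in a seven-membered acyl alkyl rhodacycle, and C–C reductive elimination joins C3 to the acyl carbon C4 and returns the catalyst. The closest known reaction type is the rhodium-catalysed enantioselective endo-hydroacylation of 1,1-disubstituted alkenes, shown for 2-(2-substituted allyl)benzaldehydes (to 3-substituted 1-tetralones) and 4-substituted pent-4-enals (to 3-substituted cyclopentanones); new here is that the benzylic CH2 of the tether is the oxygen O1, so that the alkene is an aryl 1-alkylvinyl ether. Ring B is the only ring closed, in a formal 6-endo-trig mode in which both alkene carbons become ring members. C2 is the only new stereocentre and is set in the hydride migration, where the C2-symmetric ligand decides which face of the prochiral alkene, flanked by the tethered aryloxy group on one side and the long alkyl chain on the other, lies against Rh–H. The step needs insertion with rhodium at C3 and not at C2, which the 1,1-disubstitution (no tertiary alkyl rhodium) and the enol-ether polarisation (C2 is the hydride-accepting carbon) secure, and it needs cyclisation to outrun decarbonylation, beta-aryloxy elimination and any contact of Rh–H with the remote Z-alkene, which the 1,6-relation of CHO and =CH2 across O1 and the endocyclic, non-coplanar C2–O1 bond of the rhodacycle should secure. No atom is added or lost, since the achiral monocyclic aldehyde is an isomer of the bicyclic, stereodefined ketone.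

Step 9
Reactants: 15 (2R)-2-[(12Z)-heptadec-12-en-1-yl]-5,8-bis(methoxymethoxy)-2,3-dihydro-4H-chromen-4-one
Product: 16 (2R)-2-[(12Z)-heptadec-12-en-1-yl]-5,8-dihydroxy-2,3-dihydro-4H-chromen-4-one (target)
Conditions: HCl (1.25 M in MeOH), THF, rt to 40 °C, argon
Reagents that add atoms: none
Why: Acid-catalysed transacetalisation turns the aryl MOM ethers into dimethoxymethane under conditions that touch neither the Z-alkene nor the base-sensitive C2–O1 bond (retro-oxa-Michael), and no base is used once C2 is set.

**Compound list**
1 | hex-1-yne | CCCCC#C | starting material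
2 | 12-bromododecanoic acid | OC(=O)CCCCCCCCCCCBr | starting material
3 | lithium hex-1-yn-1-ide | CCCCC#C[Li] | intermediate
4 | octadec-13-ynoic acid | CCCCC#CCCCCCCCCCCCC(=O)O | intermediate
5 | (13Z)-octadec-13-enoic acid | CCCC/C=C\CCCCCCCCCCCC(=O)O | intermediate
6 | hydroquinone (benzene-1,4-diol) | Oc1ccc(O)cc1 | starting material
7 | 1,4-bis(methoxymethoxy)benzene | COCOc1ccc(OCOC)cc1 | intermediate
8 | 2,5-bis(methoxymethoxy)phenyllithium | [Li]c1cc(OCOC)ccc1OCOC | intermediate
9 | dimethyl [2,5-bis(methoxymethoxy)phenyl]boronate | COB(OC)c1cc(OCOC)ccc1OCOC | intermediate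
10 | 2,5-bis(methoxymethoxy)phenol | Oc1cc(OCOC)ccc1OCOC | intermediate
11 | 2,5-bis(methoxymethoxy)phenyl (13Z)-octadec-13-enoate | CCCC/C=C\CCCCCCCCCCCC(=O)Oc1cc(OCOC)ccc1OCOC | intermediate
12 | 1,4-bis(methoxymethoxy)-2-{[(14Z)-nonadeca-1,14-dien-2-yl]oxy}benzene | CCCC/C=C\CCCCCCCCCCCC(=C)Oc1cc(OCOC)ccc1OCOC | intermediate
13 | ring-lithiated enol ether (lithium between the enol-ether oxygen and an OMOM group) | CCCC/C=C\CCCCCCCCCCCC(=C)Oc1c([Li])c(OCOC)ccc1OCOC | intermediate
14 | 3,6-bis(methoxymethoxy)-2-{[(14Z)-nonadeca-1,14-dien-2-yl]oxy}benzaldehyde | CCCC/C=C\CCCCCCCCCCCC(=C)Oc1c(C=O)c(OCOC)ccc1OCOC | intermediate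
15 | (2R)-2-[(12Z)-heptadec-12-en-1-yl]-5,8-bis(methoxymethoxy)-2,3-dihydro-4H-chromen-4-one | CCCC/C=C\CCCCCCCCCCC[C@@H]1CC(=O)c2c(OCOC)ccc(OCOC)c2O1 | intermediate
16 | (2R)-2-[(12Z)-heptadec-12-en-1-yl]-5,8-dihydroxy-2,3-dihydro-4H-chromen-4-one | CCCC/C=C\CCCCCCCCCCC[C@@H]1CC(=O)c2c(O)ccc(O)c2O1 | target

**Step count**
Total step count: 9.
Longest linear sequence: 7 (steps 1, 2, 5, 6, 7, 8, 9, or equally steps 3 to 9).

**Steps most likely to fail**

1. Step 8 (proposed new method).
- What may go wrong: decarbonylation of the acyl rhodium hydride; migration of the 1,1-disubstituted double bond into the chain by reversible insertion; beta-aryloxy elimination from the alkyl rhodium; poor facial selectivity; Z-to-E drift of the remote alkene.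
- Fallback (known chemistry, sets out from 5 and 10, comes back at 15): the stereocentre is obtained by resolution, and the same C3–C4 bond is closed with reversed polarity.
- Acid 5 is reduced with LiAlH4 to (13Z)-octadec-13-en-1-ol F1. This is oxidised with Dess–Martin periodinane to (13Z)-octadec-13-enal F2.
- A Corey–Chaykovsky reaction (trimethylsulfonium iodide, NaH, DMSO) converts F2 into racemic 2-[(12Z)-heptadec-12-en-1-yl]oxirane F3.
- Hydrolytic kinetic resolution with (R,R)-(salen)Co(OAc) (trivalent cobalt) and 0.45 equiv of water gives (2S,14Z)-nonadec-14-ene-1,2-diol F4.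
- The primary hydroxyl of F4 is tosylated (TsCl, Et3N, cat. Bu2SnO) to (2S,14Z)-2-hydroxynonadec-14-en-1-yl 4-methylbenzenesulfonate F5.
- Phenol 10 is formylated at its only free ortho position (MgCl2, Et3N, paraformaldehyde, MeCN) to 2-hydroxy-3,6-bis(methoxymethoxy)benzaldehyde F6.
- A Mitsunobu reaction of F6 with F5 (PPh3, DIAD) proceeds with inversion to (2R,14Z)-2-[2-formyl-3,6-bis(methoxymethoxy)phenoxy]nonadec-14-en-1-yl 4-methylbenzenesulfonate F7.
- An N-heterocyclic carbene (thiazolium salt, DBU, toluene) turns the formyl carbon into an acyl anion equivalent. It displaces the primary tosylate intramolecularly (6-exo-tet), a closure known for salicylaldehyde-derived tosylates, and gives 15.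

2. Step 7.
- What may go wrong: lithiation next to the other OMOM group instead of the in-between position, or competing allylic deprotonation beside the enol ether.
- Fallback (sets out from 7 through 8, comes back at 13 and so at 14): the site is fixed by a halogen before the chain is attached.
- Aryllithium 8 is quenched with BrCF2CF2Br to 2-bromo-1,4-bis(methoxymethoxy)benzene F8.
- LiTMP in the presence of B(Oi-Pr)3 at −78 °C metalates the CH between Br and OMOM and traps it as diisopropyl [2-bromo-3,6-bis(methoxymethoxy)phenyl]boronate F9. This is oxidised in the same flask (H2O2, AcOH) to 2-bromo-3,6-bis(methoxymethoxy)phenol F10.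
- Steglich esterification with 5 gives 2-bromo-3,6-bis(methoxymethoxy)phenyl (13Z)-octadec-13-enoate F11.
- Petasis methylenation gives 2-bromo-1,4-bis(methoxymethoxy)-3-{[(14Z)-nonadeca-1,14-dien-2-yl]oxy}benzene F12.
- Bromine–lithium exchange (n-BuLi, THF, −78 °C) delivers 13, which DMF converts into 14.

3. Step 9.
- What may go wrong: acid-induced opening of ring B with erosion of configuration at C2, sluggish loss of the C8 acetal, or air oxidation of the hydroquinone.
- Fallback (sets out from 15, comes back at 16): oxidative instead of solvolytic unmasking.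
- (NH4)2Ce(NO3)6 in MeCN/H2O at 0 °C oxidises the hydroquinone bis-acetal to (2R)-2-[(12Z)-heptadec-12-en-1-yl]-2,3-dihydro-4H-chromene-4,5,8-trione F13.
- Na2S2O4 in EtOAc/H2O at rt reduces F13 at near-neutral pH to 16.

**Further compounds**
F1 | step 8 | (13Z)-octadec-13-en-1-ol | CCCC/C=C\CCCCCCCCCCCCO
F2 | step 8 | (13Z)-octadec-13-enal | CCCC/C=C\CCCCCCCCCCCC=O
F3 | step 8 | racemic 2-[(12Z)-heptadec-12-en-1-yl]oxirane | CCCC/C=C\CCCCCCCCCCCC1CO1
F4 | step 8 | (2S,14Z)-nonadec-14-ene-1,2-diol | CCCC/C=C\CCCCCCCCCCC[C@@H](CO)O
F5 | step 8 | (2S,14Z)-2-hydroxynonadec-14-en-1-yl 4-methylbenzenesulfonate | CCCC/C=C\CCCCCCCCCCC[C@@H](COS(=O)(=O)c1ccc(C)cc1)O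
F6 | step 8 | 2-hydroxy-3,6-bis(methoxymethoxy)benzaldehyde | O=Cc1c(O)c(OCOC)ccc1OCOC
F7 | step 8 | (2R,14Z)-2-[2-formyl-3,6-bis(methoxymethoxy)phenoxy]nonadec-14-en-1-yl 4-methylbenzenesulfonate | CCCC/C=C\CCCCCCCCCCC[C@H](COS(=O)(=O)c1ccc(C)cc1)Oc1c(C=O)c(OCOC)ccc1OCOC
F8 | step 7 | 2-bromo-1,4-bis(methoxymethoxy)benzene | COCOc1ccc(OCOC)c(Br)c1
F9 | step 7 | diisopropyl [2-bromo-3,6-bis(methoxymethoxy)phenyl]boronate | CC(C)OB(OC(C)C)c1c(Br)c(OCOC)ccc1OCOC
F10 | step 7 | 2-bromo-3,6-bis(methoxymethoxy)phenol | Oc1c(Br)c(OCOC)ccc1OCOC
F11 | step 7 | 2-bromo-3,6-bis(methoxymethoxy)phenyl (13Z)-octadec-13-enoate | CCCC/C=C\CCCCCCCCCCCC(=O)Oc1c(Br)c(OCOC)ccc1OCOC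
F12 | step 7 | 2-bromo-1,4-bis(methoxymethoxy)-3-{[(14Z)-nonadeca-1,14-dien-2-yl]oxy}benzene | CCCC/C=C\CCCCCCCCCCCC(=C)Oc1c(Br)c(OCOC)ccc1OCOC
F13 | step 9 | (2R)-2-[(12Z)-heptadec-12-en-1-yl]-2,3-dihydro-4H-chromene-4,5,8-trione | CCCC/C=C\CCCCCCCCCCC[C@@H]1CC(=O)C2=C(O1)C(=O)C=CC2=O
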